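Ring carbon C1, the quaternary stereocentre of the cyclohexenedione, carries two CH2–C=O arms: ring methylene C6 with ketone C5, and the CH2CO2Me group. The route reads the two methylenes as the α-carbons of a 3,3-disubstituted cyclobutanone, achiral at this carbon, whose carbonyl becomes the ester. The precursor is a 3-oxocyclobutyl γ-keto ester. In the key step a chiral lithium amide enolises one diastereotopic methylene, the enolate closes the six-membered ring by Claisen acylation at the tethered ester (C6–C5 bond), and the released methoxide opens the strained four-membered ketone. One isomerisation thus forms the ring and sets C1; dehydrogenation and deprotection finish the synthesis.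

Key step: step 9

Numbering: ring C1 (quaternary), C2 (C=O), C3=C4, C5 (C=O), C6 (CH2) as in the target; side chain C1′–C16′ counted from the ring. "Acetonide chain" stands for (2E,6E,10E)-11-[(4S,5R)-2,2-dimethyl-5-(2-methylprop-1-en-1-yl)-1,3-dioxolan-4-yl]-3,7-dimethyldodeca-2,6,10-trien-1-yl, the C12′,C13′-acetonide of the target side chain.

Assumption: the sense of induction of the chiral lithium amide in step 9 has to be fixed by experiment; the route is written for the enantiomer that delivers the drawn configuration at C1.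

Step 1
Reactants: 1 methyl 3,3-dimethoxycyclobutane-1-carboxylate; 2 (2E,6E)-farnesyl bromide
Product: 3 methyl 3,3-dimethoxy-1-[(2E,6E)-3,7,11-trimethyldodeca-2,6,10-trien-1-yl]cyclobutane-1-carboxylate
Conditions: LiN(i-Pr)2, THF, −78 °C; then 2, −78 → 0 °C
Reagents that add atoms: none
Why: Alkylation of the lithium ester enolate with the primary allylic bromide (SN2, E geometry retained) builds the quaternary carbon, which is not yet a stereocentre because the cyclobutane keeps a mirror plane through it.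

Step 2
Reactants: 3 methyl 3,3-dimethoxy-1-[(2E,6E)-3,7,11-trimethyldodeca-2,6,10-trien-1-yl]cyclobutane-1-carboxylate
Product: 4 methyl 1-[(2E,6E,10E)-12-hydroxy-3,7,11-trimethyldodeca-2,6,10-trien-1-yl]-3,3-dimethoxycyclobutane-1-carboxylate
Conditions: SeO2 (cat.), t-BuOOH, salicylic acid (cat.), CH2Cl2, 0 °C → rt, stopped at partial conversion, recovered 3 recycled
Reagents that add atoms: selenium dioxide, O=[Se]=O (donor of the oxygen atom); tert-butyl hydroperoxide, CC(C)(C)OO (restores the selenium dioxide)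
Why: Riley-type allylic oxidation (ene reaction, then [2,3]-sigmatropic shift) should take place at the E-methyl group of the terminal, most accessible trisubstituted alkene, which fixes the 10′E geometry.

Step 3
Reactants: 4 methyl 1-[(2E,6E,10E)-12-hydroxy-3,7,11-trimethyldodeca-2,6,10-trien-1-yl]-3,3-dimethoxycyclobutane-1-carboxylate
Product: 5 methyl 3,3-dimethoxy-1-[(2E,6E,10E)-3,7,11-trimethyl-12-oxododeca-2,6,10-trien-1-yl]cyclobutane-1-carboxylate
Conditions: MnO2, CH2Cl2, rt
Reagents that add atoms: none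
Why: MnO2 oxidises only the allylic alcohol to the E-enal and leaves the isolated alkenes, the ketal and the ester untouched.

Step 4
Reactants: 5 methyl 3,3-dimethoxy-1-[(2E,6E,10E)-3,7,11-trimethyl-12-oxododeca-2,6,10-trien-1-yl]cyclobutane-1-carboxylate; 6 allyl(diisopropylamino)dimethylsilane
Product: 8 methyl 1-[(2E,6E,10E,12S,13R)-12,13-dihydroxy-3,7,11-trimethylpentadeca-2,6,10,14-tetraen-1-yl]-3,3-dimethoxycyclobutane-1-carboxylate, via silyl borinate 7 (not isolated)
Conditions: 6, n-BuLi, TMEDA, Et2O, 0 °C; (+)-Ipc2BOMe [(+)-B-methoxydiisopinocampheylborane, from (−)-α-pinene], −78 °C; BF3·OEt2 (1 equiv); 5, −78 °C; then 30% H2O2, KF, KHCO3, THF/MeOH, rt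
Reagents that add atoms: hydrogen peroxide, OO
Why: Brown-type allylboration with the (E)-γ-silylallylborane runs through a chair transition state in which the reagent from (−)-α-pinene is expected to attack the Re face of the aldehyde (C12′ S) and the E geometry places silicon anti to oxygen, and the Tamao oxidation then replaces silicon by hydroxyl with retention (C13′ R).

Step 5
Reactants: 8 methyl 1-[(2E,6E,10E,12S,13R)-12,13-dihydroxy-3,7,11-trimethylpentadeca-2,6,10,14-tetraen-1-yl]-3,3-dimethoxycyclobutane-1-carboxylate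
Product: 9 methyl 1-[(2E,6E,10E)-11-[(4S,5R)-5-ethenyl-2,2-dimethyl-1,3-dioxolan-4-yl]-3,7-dimethyldodeca-2,6,10-trien-1-yl]-3,3-dimethoxycyclobutane-1-carboxylate
Conditions: 2,2-dimethoxypropane, PPTS (cat.), CH2Cl2, rt
Reagents that add atoms: 2,2-dimethoxypropane, COC(C)(C)OC
Why: Acid-catalysed transketalisation closes the cis-dioxolane on the anti-diol under anhydrous conditions that leave the dimethyl ketal of the cyclobutanone in place.

Step 6
Reactants: 9 methyl 1-[(2E,6E,10E)-11-[(4S,5R)-5-ethenyl-2,2-dimethyl-1,3-dioxolan-4-yl]-3,7-dimethyldodeca-2,6,10-trien-1-yl]-3,3-dimethoxycyclobutane-1-carboxylate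
Product: 10 methyl 1-(acetonide chain)-3,3-dimethoxycyclobutane-1-carboxylate
Conditions: 2-methylbut-2-ene (excess), second-generation Grubbs catalyst RuCl2(=CHPh)(PCy3)(H2IMes) (5 mol %), CH2Cl2, 40 °C
Reagents that add atoms: 2-methylbut-2-ene, CC=C(C)C
Why: Olefin cross-metathesis of the only monosubstituted alkene with excess 2-methylbut-2-ene installs the isopropylidene terminus, the trisubstituted alkenes of the chain being too hindered to enter the catalytic cycle.

Step 7
Reactants: 10 methyl 1-(acetonide chain)-3,3-dimethoxycyclobutane-1-carboxylate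
Product: 12 1-(acetonide chain)-3-oxocyclobutane-1-carboxylic acid, via ketal acid 11 (not isolated)
Conditions: LiOH, THF/MeOH/H2O, 60 °C; then 1 M HCl, acetone/H2O, rt
Reagents that add atoms: lithium hydroxide, [Li+].[OH-] (carboxyl oxygen); water, O (ketone oxygen)
Why: Saponification of the hindered ester followed by acid-catalysed ketal exchange in aqueous acetone frees the acid and the cyclobutanone, the acetonide being held in place by the acetone solvent.

Step 8
Reactants: 12 1-(acetonide chain)-3-oxocyclobutane-1-carboxylic acid; 13 methyl 3-bromopropanoate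
Product: 15 methyl 4-[1-(acetonide chain)-3-oxocyclobutyl]-4-oxobutanoate, via acid chloride 14 (not isolated)
Conditions: 1-chloro-N,N,2-trimethylprop-1-en-1-amine, CH2Cl2, 0 °C → rt; then BrZnCH2CH2CO2Me (from 13, Zn, I2 cat., DMA, 70 °C), Pd(PPh3)4 (5 mol %), THF, 0 °C → rt
Reagents that add atoms: none
Why: The acid chloride, formed under neutral conditions, undergoes Negishi acylation with the ester-bearing alkylzinc reagent, which adds to neither the cyclobutanone nor the new ketone and so delivers the γ-keto ester.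

Step 9
Reactants: 15 methyl 4-[1-(acetonide chain)-3-oxocyclobutyl]-4-oxobutanoate
Product: 17 methyl 2-[(1R)-1-(acetonide chain)-2,5-dioxocyclohexyl]acetate, via bicyclic trione 16 (not isolated)
Conditions: C2-symmetric bis(1-phenylethyl)amine hydrochloride in the enantiomer that leads to (1R)-17, n-BuLi (2 equiv per amine, gives LiN(CHMePh)2 and LiCl), THF, −78 → 0 °C; 15, −100 → −20 °C; then MeOH, 0 °C → rt; AcOH
Reagents that add atoms: methanol, CO (its methoxide exchanges with the one expelled in the ring closure and ends in the ester)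
Why: Proposed new method: the chiral lithium amide should remove a proton from one of the two diastereotopic α-methylene groups of the cyclobutanone (the pro-S one, future C6), the lithium enolate then attacks the tethered methyl ester in a Dieckmann-type Claisen acylation that forms the C6–C5 bond, and the expelled methoxide adds to the strained four-membered ketone of the 2-acylcyclobutanone 16, whose retro-Claisen cleavage turns that ketone into the CH2CO2Me arm. The closest known reaction types are the desymmetrisation of 3-substituted cyclobutanones by chiral lithium amides, the Dieckmann condensation and the alkoxide-induced ring opening of 2-acylcyclobutanones, which have not been joined in one stereoselective isomerisation. The six-membered ring closes in a 6-(enolexo)-exo-trig mode, the transient ring fusion being necessarily cis. The only lasting new stereocentre is C1, which becomes stereogenic once its two methylene arms are differentiated and is therefore set by the chiral base, while the CH stereocentre at the ring fusion is erased on ring opening. The step needs site selectivity in the deprotonation and regioselectivity in the cleavage: the cyclobutanone α-hydrogens are the most acidic ones in 15 and the side-chain ketone is shielded by the quaternary carbon, enolates formed at C3 or C4 cannot reach a carbonyl group through an unstrained ring and return on quench, and only attack at the four-membered ketone releases ring strain, so that the six-membered 1,4-dione should survive.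

Step 10
Reactants: 17 methyl 2-[(1R)-1-(acetonide chain)-2,5-dioxocyclohexyl]acetate
Product: 18 methyl 2-[(1R)-1-(acetonide chain)-2,5-dioxocyclohex-3-en-1-yl]acetate
Conditions: IBX, 4-methoxypyridine N-oxide, DMSO, rt → 40 °C
Reagents that add atoms: none
Why: IBX dehydrogenation of the ketone through its enol can only introduce the C3=C4 double bond, because quaternary C1 blocks every other enone and any aromatisation.

Step 11
Reactants: 18 methyl 2-[(1R)-1-(acetonide chain)-2,5-dioxocyclohex-3-en-1-yl]acetate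
Product: 19 methyl 2-[(1R)-1-[(2E,6E,10E,12S,13R)-12,13-dihydroxy-3,7,11,15-tetramethylhexadeca-2,6,10,14-tetraen-1-yl]-2,5-dioxocyclohex-3-en-1-yl]acetate
Conditions: AcOH/H2O/THF (3:1:1), 40 °C
Reagents that add atoms: none
Why: Mild aqueous acid hydrolyses the cis-dioxolane at its acetal carbon, so that the allylic C–O bonds, the ene-dione and the methyl ester should stay intact and the anti-diol is released unchanged.

Compound list
1 | methyl 3,3-dimethoxycyclobutane-1-carboxylate | COC(=O)C1CC(OC)(OC)C1 | starting material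
2 | (2E,6E)-farnesyl bromide [(2E,6E)-1-bromo-3,7,11-trimethyldodeca-2,6,10-triene] | BrC/C=C(\C)CC/C=C(\C)CCC=C(C)C | starting material
3 | methyl 3,3-dimethoxy-1-[(2E,6E)-3,7,11-trimethyldodeca-2,6,10-trien-1-yl]cyclobutane-1-carboxylate | COC(=O)C1(C/C=C(\C)CC/C=C(\C)CCC=C(C)C)CC(OC)(OC)C1 | intermediate
4 | methyl 1-[(2E,6E,10E)-12-hydroxy-3,7,11-trimethyldodeca-2,6,10-trien-1-yl]-3,3-dimethoxycyclobutane-1-carboxylate | COC(=O)C1(C/C=C(\C)CC/C=C(\C)CC/C=C(\C)CO)CC(OC)(OC)C1 | intermediate
5 | methyl 3,3-dimethoxy-1-[(2E,6E,10E)-3,7,11-trimethyl-12-oxododeca-2,6,10-trien-1-yl]cyclobutane-1-carboxylate | COC(=O)C1(C/C=C(\C)CC/C=C(\C)CC/C=C(\C)C=O)CC(OC)(OC)C1 | intermediate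
6 | allyl(diisopropylamino)dimethylsilane | C=CC[Si](C)(C)N(C(C)C)C(C)C | starting material
7 | bis(isopinocampheyl)borinate of methyl 1-[(2E,6E,10E,12S,13R)-13-[(diisopropylamino)dimethylsilyl]-12-hydroxy-3,7,11-trimethylpentadeca-2,6,10,14-tetraen-1-yl]-3,3-dimethoxycyclobutane-1-carboxylate (not isolated) | COC(=O)C1(C/C=C(\C)CC/C=C(\C)CC/C=C(\C)[C@H](OB([C@H]2C[C@H]3C[C@H](C3(C)C)[C@@H]2C)[C@H]2C[C@H]3C[C@H](C3(C)C)[C@@H]2C)[C@H]([Si](C)(C)N(C(C)C)C(C)C)C=C)CC(OC)(OC)C1 | intermediate
8 | methyl 1-[(2E,6E,10E,12S,13R)-12,13-dihydroxy-3,7,11-trimethylpentadeca-2,6,10,14-tetraen-1-yl]-3,3-dimethoxycyclobutane-1-carboxylate | COC(=O)C1(C/C=C(\C)CC/C=C(\C)CC/C=C(\C)[C@H](O)[C@H](O)C=C)CC(OC)(OC)C1 | intermediate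
9 | methyl 1-[(2E,6E,10E)-11-[(4S,5R)-5-ethenyl-2,2-dimethyl-1,3-dioxolan-4-yl]-3,7-dimethyldodeca-2,6,10-trien-1-yl]-3,3-dimethoxycyclobutane-1-carboxylate | COC(=O)C1(C/C=C(\C)CC/C=C(\C)CC/C=C(\C)[C@@H]2OC(C)(C)O[C@@H]2C=C)CC(OC)(OC)C1 | intermediate
10 | methyl 1-(acetonide chain)-3,3-dimethoxycyclobutane-1-carboxylate | COC(=O)C1(C/C=C(\C)CC/C=C(\C)CC/C=C(\C)[C@@H]2OC(C)(C)O[C@@H]2C=C(C)C)CC(OC)(OC)C1 | intermediate
11 | 1-(acetonide chain)-3,3-dimethoxycyclobutane-1-carboxylic acid (not isolated) | OC(=O)C1(C/C=C(\C)CC/C=C(\C)CC/C=C(\C)[C@@H]2OC(C)(C)O[C@@H]2C=C(C)C)CC(OC)(OC)C1 | intermediate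
12 | 1-(acetonide chain)-3-oxocyclobutane-1-carboxylic acid | OC(=O)C1(C/C=C(\C)CC/C=C(\C)CC/C=C(\C)[C@@H]2OC(C)(C)O[C@@H]2C=C(C)C)CC(=O)C1 | intermediate
13 | methyl 3-bromopropanoate | COC(=O)CCBr | starting material
14 | 1-(acetonide chain)-3-oxocyclobutane-1-carbonyl chloride (not isolated) | ClC(=O)C1(C/C=C(\C)CC/C=C(\C)CC/C=C(\C)[C@@H]2OC(C)(C)O[C@@H]2C=C(C)C)CC(=O)C1 | intermediate
15 | methyl 4-[1-(acetonide chain)-3-oxocyclobutyl]-4-oxobutanoate | COC(=O)CCC(=O)C1(C/C=C(\C)CC/C=C(\C)CC/C=C(\C)[C@@H]2OC(C)(C)O[C@@H]2C=C(C)C)CC(=O)C1 | intermediate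
16 | (1S,6R)-1-(acetonide chain)bicyclo[4.2.0]octane-2,5,7-trione, cis-fused, present as its lithium enolate (not isolated) | O=C1C[C@]2(C/C=C(\C)CC/C=C(\C)CC/C=C(\C)[C@@H]3OC(C)(C)O[C@@H]3C=C(C)C)C(=O)CCC(=O)[C@H]12 | intermediate
17 | methyl 2-[(1R)-1-(acetonide chain)-2,5-dioxocyclohexyl]acetate | COC(=O)C[C@@]1(C/C=C(\C)CC/C=C(\C)CC/C=C(\C)[C@@H]2OC(C)(C)O[C@@H]2C=C(C)C)CC(=O)CCC1=O | intermediate
18 | methyl 2-[(1R)-1-(acetonide chain)-2,5-dioxocyclohex-3-en-1-yl]acetate | COC(=O)C[C@@]1(C/C=C(\C)CC/C=C(\C)CC/C=C(\C)[C@@H]2OC(C)(C)O[C@@H]2C=C(C)C)CC(=O)C=CC1=O | intermediate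
19 | methyl 2-[(1R)-1-[(2E,6E,10E,12S,13R)-12,13-dihydroxy-3,7,11,15-tetramethylhexadeca-2,6,10,14-tetraen-1-yl]-2,5-dioxocyclohex-3-en-1-yl]acetate | COC(=O)C[C@@]1(C/C=C(\C)CC/C=C(\C)CC/C=C(\C)[C@H](O)[C@H](O)C=C(C)C)CC(=O)C=CC1=O | target

Total step count: 11. Longest linear sequence: 11 steps (from 1 or 2 to 19).

Steps most likely to fail

Step 9 (Proposed new method). The deprotonation may discriminate the two diastereotopic methylenes poorly. Enolisation next to the side-chain ketone may compete. Retro-Dieckmann equilibration during the methoxide stage may erode the diastereomeric purity. The fallback uses known chemistry, the rhodium-catalysed enantioselective carbonyl carboacylation of 3,3-disubstituted cyclobutanones; it sets out from 12 and comes back at 17. Acid 12 is converted into chloride 14 as in step 8 and coupled with [2-(1,3-dioxolan-2-yl)ethyl]zinc bromide under Pd(PPh3)4 to give 3-(acetonide chain)-3-[3-(1,3-dioxolan-2-yl)propanoyl]cyclobutan-1-one F1. Transacetalisation with TsOH in wet acetone frees the aldehyde, 4-[1-(acetonide chain)-3-oxocyclobutyl]-4-oxobutanal F2. Heating F2 with [Rh(C2H4)2Cl]2 and the DTBM-SEGPHOS enantiomer that selects the pro-S methylene (toluene, 110–130 °C) lets monovalent rhodium insert into one diastereotopic C(O)–CH2 bond; the aldehyde then inserts into the Rh–CH2 bond (the same C6–C5 bond) and acyl–oxygen reductive elimination gives the bridged lactone (1S,5R)-5-(acetonide chain)-2-oxabicyclo[3.3.1]nonane-3,6-dione F3. NaOMe in MeOH at 0 °C opens the lactone to methyl 2-[(1R,5S)-5-hydroxy-1-(acetonide chain)-2-oxocyclohexyl]acetate F4, and Dess–Martin oxidation of the C5 alcohol gives 17.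

Step 2. The allylic oxidation may show poor site selectivity among the three trisubstituted alkenes, or over-oxidise. The fallback sets out from 3 and comes back at 5, replacing oxidation of the terminal methyl group by cleavage and rebuilding of the terminal alkene. NBS in aqueous THF at 0 °C should give the terminal bromohydrin methyl 1-[(2E,6E)-10-bromo-11-hydroxy-3,7,11-trimethyldodeca-2,6-dien-1-yl]-3,3-dimethoxycyclobutane-1-carboxylate F5 (both C10′ epimers). K2CO3 in MeOH closes the epoxide methyl 1-[(2E,6E)-9-(3,3-dimethyloxiran-2-yl)-3,7-dimethylnona-2,6-dien-1-yl]-3,3-dimethoxycyclobutane-1-carboxylate F6. HIO4 in aqueous THF at 0 °C cleaves it to the aldehyde methyl 1-[(2E,6E)-3,7-dimethyl-10-oxodeca-2,6-dien-1-yl]-3,3-dimethoxycyclobutane-1-carboxylate F7. Wittig olefination with 2-(triphenylphosphoranylidene)propanal (toluene, 90 °C) then gives the E-enal 5.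

Step 10. The dehydrogenation may stall at low conversion, or IBX may attack allylic positions of the polyene. The fallback sets out from 17 and comes back at 18, separating enolisation from oxidation (Saegusa–Ito sequence). TMSOTf and Et3N in CH2Cl2 at 0 °C should give the conjugated bis(silyl) dienol ether methyl 2-[(1R)-1-(acetonide chain)-2,5-bis(trimethylsilyloxy)cyclohexa-2,4-dien-1-yl]acetate F8. Pd(OAc)2 in MeCN then removes both silyl groups oxidatively and gives ene-dione 18.

Further compounds
F1 | step 9 | 3-(acetonide chain)-3-[3-(1,3-dioxolan-2-yl)propanoyl]cyclobutan-1-one | O=C(CCC1OCCO1)C1(C/C=C(\C)CC/C=C(\C)CC/C=C(\C)[C@@H]2OC(C)(C)O[C@@H]2C=C(C)C)CC(=O)C1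
F2 | step 9 | 4-[1-(acetonide chain)-3-oxocyclobutyl]-4-oxobutanal | O=CCCC(=O)C1(C/C=C(\C)CC/C=C(\C)CC/C=C(\C)[C@@H]2OC(C)(C)O[C@@H]2C=C(C)C)CC(=O)C1
F3 | step 9 | (1S,5R)-5-(acetonide chain)-2-oxabicyclo[3.3.1]nonane-3,6-dione | O=C1C[C@@]2(C/C=C(\C)CC/C=C(\C)CC/C=C(\C)[C@@H]3OC(C)(C)O[C@@H]3C=C(C)C)C[C@@H](O1)CCC2=O
F4 | step 9 | methyl 2-[(1R,5S)-5-hydroxy-1-(acetonide chain)-2-oxocyclohexyl]acetate | COC(=O)C[C@@]1(C/C=C(\C)CC/C=C(\C)CC/C=C(\C)[C@@H]2OC(C)(C)O[C@@H]2C=C(C)C)C[C@@H](O)CCC1=O
F5 | step 2 | methyl 1-[(2E,6E)-10-bromo-11-hydroxy-3,7,11-trimethyldodeca-2,6-dien-1-yl]-3,3-dimethoxycyclobutane-1-carboxylate (both C10′ epimers) | COC(=O)C1(C/C=C(\C)CC/C=C(\C)CCC(Br)C(C)(C)O)CC(OC)(OC)C1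
F6 | step 2 | methyl 1-[(2E,6E)-9-(3,3-dimethyloxiran-2-yl)-3,7-dimethylnona-2,6-dien-1-yl]-3,3-dimethoxycyclobutane-1-carboxylate (racemic at the oxirane carbon) | COC(=O)C1(C/C=C(\C)CC/C=C(\C)CCC2OC2(C)C)CC(OC)(OC)C1
F7 | step 2 | methyl 1-[(2E,6E)-3,7-dimethyl-10-oxodeca-2,6-dien-1-yl]-3,3-dimethoxycyclobutane-1-carboxylate | COC(=O)C1(C/C=C(\C)CC/C=C(\C)CCC=O)CC(OC)(OC)C1
F8 | step 10 | methyl 2-[(1R)-1-(acetonide chain)-2,5-bis(trimethylsilyloxy)cyclohexa-2,4-dien-1-yl]acetate | COC(=O)C[C@@]1(C/C=C(\C)CC/C=C(\C)CC/C=C(\C)[C@@H]2OC(C)(C)O[C@@H]2C=C(C)C)CC(O[Si](C)(C)C)=CC=C1O[Si](C)(C)C
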